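**Plan**

1. Skeleton labels: C1 allyl bridgehead, C2 CH2, C3 CH(OMe), C4 C=O, C5 OMe bridgehead, C6 CH(aryl), C7 CH(CH3), C8 CH(OH) bridge, C9 the methyl carbon on C7, O8 the oxygen on C8.
2. Retrosynthesis: the C3–OMe group and the C8–H bond go first (leaving a C4 carbonyl and a C8 ketone). Next the C1–C7 bond is cut by a retro-pinacol shift that returns C7 to C8, together with the C1–allyl bond. Then C5–C6 and C7–C8 of the resulting cyclobutane are cut ([2+2]), and last the O8–Si–C9 link and the arene-derived enone.
3. Enabling feature: the five-membered ring C1–C7–C6–C5–C8 is the cyclobutane C8–C5–C6–C7 with C1 inserted beside the oxygen-bearing C8, so a 6–4 photoadduct can be enlarged by a 1,2-shift. C9 stands 1,3 to O8 on one face of that cyclobutane, so one SiMe2 unit can tie the propenylarene to the enol oxygen and later be replaced by hydrogen.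
4. Forward order: the ring C1–C2–C3–C4–C5–C8 comes from an arene by phenol oxidation to a quinone monoketal. The oxasilolane and the cyclobutane close together in the photocycloaddition. The cyclobutane then becomes the five-membered ring of the bicyclo[3.2.1]octane in the pinacol step, followed by C8 reduction, C3 methoxylation and debenzylation.
5. Stereochemistry: C5, C6, C7 and the cis fusion (later C1) come from the tethered photocycloaddition of the E-alkene. C8 comes from hydride attack anti to the axial ketal methoxy group, and C3 from face-selective protonation of a methoxy enolate. The absolute configuration comes from chromatographic separation of the enantiomers of the ring-expanded ketone, because the α-oxygenated, ketal-bearing enone (no α-hydrogen, acid-labile groups) offers no reliable handle for a chiral Lewis acid.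

Key step: step 8

Remark: 2-hydroxy-3,4-dimethoxybenzaldehyde, 3-(benzyloxy)-4-methoxybenzaldehyde, allyl(chloro)dimethylsilane and allylmagnesium bromide are taken as commercial.
Remark: the photoadduct and the two compounds that follow it are racemic; their SMILES show the enantiomer that leads to the target, and the C1 carbinol centre of the latter two (an epimer mixture, destroyed in step 11) is left undefined.
Remark: names of the bicyclic compounds use the skeleton labels above; endo means facing the C2–C4 bridge, exo means facing C8.

**Route**

Step 1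
Reactants: 1 2-hydroxy-3,4-dimethoxybenzaldehyde
Product: 2 2-(benzyloxy)-3,4-dimethoxybenzaldehyde
Conditions: BnBr, K2CO3, DMF, rt
Reagents that add atoms: benzyl bromide, BrCc1ccccc1
Why: Williamson ether synthesis, in which the acidic ortho-formyl phenol is benzylated cleanly as its phenoxide by the primary bromide.

Step 2
Reactants: 2 2-(benzyloxy)-3,4-dimethoxybenzaldehyde
Product: 4 2-(benzyloxy)-3,4-dimethoxyphenol, via aryl formate 3 (not isolated)
Conditions: mCPBA, CH2Cl2, 0 °C to rt; then K2CO3 (cat.), MeOH, 0 °C
Reagents that add atoms: 3-chloroperbenzoic acid, OOC(=O)c1cccc(Cl)c1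
Why: Dakin-type Baeyer–Villiger oxidation, in which the electron-rich aryl group migrates to oxygen and the formate is then cleaved by catalytic methoxide without touching the benzyl ether.

Step 3
Reactants: 4 2-(benzyloxy)-3,4-dimethoxyphenol
Product: 5 2-(benzyloxy)-3,4,4-trimethoxycyclohexa-2,5-dien-1-one
Conditions: PhI(OAc)2, MeOH, 0 °C
Reagents that add atoms: methanol, CO
Why: oxidative dearomatisation with a hypervalent iodine reagent, in which methanol attacks the activated phenol para to oxygen at the methoxy-bearing carbon and gives the para-quinone monoketal.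

Step 4
Reactants: 5 2-(benzyloxy)-3,4,4-trimethoxycyclohexa-2,5-dien-1-one
Product: 7 2-hydroxy-3,4,4-trimethoxycyclohex-2-en-1-one, via benzyloxy enone 6 (not isolated)
Conditions: H2 (1 atm), Rh/Al2O3, EtOAc, rt; then Pd/C, H2 (1 atm), rt
Reagents that add atoms: none
Why: chemoselective catalytic hydrogenation then hydrogenolysis, in which rhodium saturates the disubstituted enone double bond without cleaving the allylic ketal C–O bonds, the tetrasubstituted push–pull double bond stays, and palladium then removes the enol benzyl group.

Step 5
Reactants: 7 2-hydroxy-3,4,4-trimethoxycyclohex-2-en-1-one and 8 allyl(chloro)dimethylsilane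
Product: 9 2-{[allyl(dimethyl)silyl]oxy}-3,4,4-trimethoxycyclohex-2-en-1-one
Conditions: Et3N, CH2Cl2, 0 °C
Reagents that add atoms: none
Why: O-silylation of an acidic diosphenol-type enol by a chlorosilane with an amine base, the product being handled without aqueous acid because the silyl enol ether is labile.

Step 6
Reactants: 10 3-(benzyloxy)-4-methoxybenzaldehyde
Product: 11 2-(benzyloxy)-1-methoxy-4-vinylbenzene
Conditions: Ph3PCH3Br, KOtBu, THF, 0 °C to rt
Reagents that add atoms: methyltriphenylphosphonium bromide, C[P+](c1ccccc1)(c1ccccc1)c1ccccc1.[Br-]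
Why: Wittig methylenation of an aromatic aldehyde by the non-stabilised ylide.

Step 7
Reactants: 9 2-{[allyl(dimethyl)silyl]oxy}-3,4,4-trimethoxycyclohex-2-en-1-one and 11 2-(benzyloxy)-1-methoxy-4-vinylbenzene
Product: 12 2-({[(E)-3-(3-benzyloxy-4-methoxyphenyl)prop-2-en-1-yl]dimethylsilyl}oxy)-3,4,4-trimethoxycyclohex-2-en-1-one
Conditions: second-generation Grubbs catalyst RuCl2(=CHPh)(PCy3)(H2IMes) (5 mol%), CH2Cl2, 40 °C
Reagents that add atoms: none
Why: olefin cross-metathesis of an allylsilane with a styrene should give the conjugated E-alkene under thermodynamic control with loss of ethene, while the tetrasubstituted enol-ether double bond does not engage the ruthenium carbene.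

Step 8
Reactants: 12 2-({[(E)-3-(3-benzyloxy-4-methoxyphenyl)prop-2-en-1-yl]dimethylsilyl}oxy)-3,4,4-trimethoxycyclohex-2-en-1-one
Product: 13 racemic photoadduct: ring C1(=O)–C2H2–C3H2–C4(OMe)2–C5(OMe)–C8, cis-fused cyclobutane C8–C5–C6–C7, 3-benzyloxy-4-methoxyphenyl on C6 on the concave face cis to C4, and an O8–SiMe2–C9H2 bridge from C8 to C7 on the convex face
Conditions: thioxanthen-9-one (20 mol%), hν (405 nm LED), degassed MeCN (5 mM), rt
Reagents that add atoms: none
Why: Thioxanthone transfers triplet energy to the electron-rich styrene, whose twisted triplet bonds through C7 to the enone carbon C8 in a five-membered cyclic arrangement (C8–O8–Si–C9–C7), and the resulting triplet 1,4-diradical (benzylic C6, methoxy-stabilised C5) closes the C5–C6 bond after intersystem crossing. The closest known reaction types are the silicon-tethered intramolecular enone–alkene [2+2] photocycloaddition and the sensitised intramolecular styrene–alkene [2+2] photocycloaddition. The oxasilolane closes by 5-exo radical attack (rule of five) and the cyclobutane by recombination of the 1,4-diradical onto the six-membered ring. C8 and C5 become cis-fused because the short tether holds C7 and then C6 on one face of the enone, C7 carries C9 cis to O8 because both lie in the five-membered ring, and C6 takes the aryl group trans to C9, as in the E-alkene and as preferred in the diradical closure, which puts it on the concave face of the carbocycle, cis to C4. The step needs head-to-tail regiochemistry (C7 to C8, C6 to C5), which the three-atom tether secures, and the aryl group on the face of C4, which the trans relation to the tethered C9 secures against the steric bias of the ketal. No absolute control is exerted, so 13 is racemic.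

Step 9
Reactants: 13 racemic photoadduct and 14 allylmagnesium bromide
Product: 15 racemic C1 allyl carbinol of the photoadduct (allyl and OH on C1, both C1 epimers, oxasilolane intact)
Conditions: THF, −78 °C; aq. NH4Cl
Reagents that add atoms: none
Why: Grignard 1,2-addition, which allylmagnesium bromide undergoes even with hindered, enolisable ketones through a cyclic six-membered transition state; the new centre C1 forms as an epimer mixture, which does not matter because C1 is ionised in step 11.

Step 10
Reactants: 15 racemic C1 allyl carbinol of the photoadduct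
Product: 16 racemic 1-allyl-6-(3-benzyloxy-4-methoxyphenyl)-4,4,5-trimethoxy-7-methyl-cis-bicyclo[4.2.0]octane-1,8-diol (skeleton labels; aryl on the concave face, C7 methyl on the convex face cis to the C8 hydroxyl; both C1 epimers)
Conditions: Bu4NF (wet, THF solution), DMF, 70 °C
Reagents that add atoms: none
Why: fluoride-promoted protodesilylation of a 1-oxa-2-silacyclopentane, the traceless end of a temporary silicon connection, in which fluoride and the neighbouring alkoxide make silicon pentacoordinate and the Si–C9 bond is cleaved with protonation by water, so C9 becomes the methyl group with C7 unchanged.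

Step 11
Reactants: 16 racemic 1,8-diol
Product: 17 1-allyl-6-endo-(3-benzyloxy-4-methoxyphenyl)-4,4,5-trimethoxy-7-exo-methylbicyclo[3.2.1]octan-8-one (single enantiomer)
Conditions: camphorsulfonic acid (0.3 equiv), HC(OMe)3, MeOH, 40 °C; then preparative HPLC on amylose tris(3,5-dimethylphenylcarbamate), hexane/2-propanol
Reagents that add atoms: none
Why: pinacol rearrangement with cyclobutane ring expansion, in which acid ionises the tertiary C1–OH rather than the cyclobutanol C8–OH, the strained exocyclic C8–C7 bond shifts to C1 on the face it already occupies (fixing C1 as the bridgehead and retaining C7) and O8 becomes the ketone, while methanol and the orthoformate keep the C4 ketal in place; the enantiomers of the racemic ketone are then separated on the chiral phase and the one drawn is carried on.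

Step 12
Reactants: 17 ring-expanded ketal ketone
Product: 19 1-allyl-6-endo-(3-benzyloxy-4-methoxyphenyl)-8-hydroxy-5-methoxy-7-exo-methylbicyclo[3.2.1]octan-4-one (hydroxyl syn to the C2–C4 bridge), via hydroxy ketal 18 (not isolated)
Conditions: LiAlH4, Et2O, −78 to 0 °C; then 2 M aq. HCl, THF, rt
Reagents that add atoms: water, O
Why: hydride reduction then acetal hydrolysis, in which the axial methoxy group of the C4 ketal and the axial C2–H shield the face of the C8 carbonyl that looks to the three-carbon bridge, so hydride should enter over the two-carbon bridge and leave the hydroxyl syn to C2–C4, after which aqueous acid unveils the C4 ketone.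

Step 13
Reactants: 19 hydroxy ketone
Product: 21 1-allyl-6-endo-(3-benzyloxy-4-methoxyphenyl)-3,8-dihydroxy-5-methoxy-7-exo-methylbicyclo[3.2.1]octan-4-one, via dilithium enolate 20 (not isolated)
Conditions: LiN(SiMe3)2 (2.5 equiv), THF, −78 °C; then 3-phenyl-2-(phenylsulfonyl)oxaziridine, −78 °C; aq. NH4Cl
Reagents that add atoms: 3-phenyl-2-(phenylsulfonyl)oxaziridine, O=S(=O)(N1OC1c1ccccc1)c1ccccc1
Why: Davis α-hydroxylation, in which excess base gives the alkoxide–enolate dianion at the only enolisable position (C3) and the N-sulfonyloxaziridine transfers oxygen to it; the C3 configuration (drawn for attack on the face towards C8) is immaterial because C3 becomes trigonal in step 14.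

Step 14
Reactants: 21 α-ketol
Product: 22 1-allyl-6-endo-(3-benzyloxy-4-methoxyphenyl)-3,8-dihydroxy-5-methoxy-7-exo-methylbicyclo[3.2.1]oct-2-en-4-one (diosphenol)
Conditions: Cu(OAc)2, MeOH/H2O, rt
Reagents that add atoms: none
Why: oxidation of an α-ketol to the 1,2-dione by Cu(OAc)2, which leaves the hindered isolated C8 carbinol alone, the dione then enolising towards C2, the only neighbouring carbon with hydrogen.

Step 15
Reactants: 22 diosphenol
Product: 23 1-allyl-6-endo-(3-benzyloxy-4-methoxyphenyl)-8-hydroxy-3,5-dimethoxy-7-exo-methylbicyclo[3.2.1]oct-2-en-4-one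
Conditions: Me3SiCHN2, MeOH/toluene, 0 °C
Reagents that add atoms: (trimethylsilyl)diazomethane, C[Si](C)(C)C=[N+]=[N-]
Why: O-methylation of the acidic diosphenol hydroxyl by a diazoalkane under neutral conditions, under which the C8 alcohol does not react and the base-sensitive β-hydroxy ketone is not exposed to base.

Step 16
Reactants: 23 methoxy enone
Product: 24 1-allyl-6-endo-(3-benzyloxy-4-methoxyphenyl)-8-hydroxy-3,5-dimethoxy-7-exo-methylbicyclo[3.2.1]octan-4-one (C3 methoxy on the side of the C6–C7 bridge)
Conditions: [(Ph3P)CuH]6, H2O (2 equiv), THF/toluene, rt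
Reagents that add atoms: none
Why: conjugate reduction with a copper hydride, in which hydride goes to C2 and the resulting enolate is protonated at C3 on the face that looks towards C8 (the other face is covered by the C6 aryl group), possibly by the C8 hydroxyl itself, which places the methoxy group on the side of the two-carbon bridge.

Step 17
Reactants: 24 benzyl ether of the target
Product: 25 (1S,3S,5S,6S,7R,8S)-1-allyl-8-hydroxy-6-(3-hydroxy-4-methoxyphenyl)-3,5-dimethoxy-7-methylbicyclo[3.2.1]octan-4-one (skeleton labels), CNP0209708.1
Conditions: BCl3, C6HMe5, CH2Cl2, −78 °C; then H2O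
Reagents that add atoms: none
Why: Lewis acid debenzylation with a cation scavenger, in which BCl3 cleaves the aryl benzyl ether at low temperature and pentamethylbenzene traps the benzyl cation, so the allyl group, the ketone, the alkyl methyl ethers (one at a bridgehead) and the aryl methyl ether should survive.

**Compound list**

1 | 2-hydroxy-3,4-dimethoxybenzaldehyde | COc1ccc(C=O)c(O)c1OC | starting material
2 | 2-(benzyloxy)-3,4-dimethoxybenzaldehyde | COc1ccc(C=O)c(OCc2ccccc2)c1OC | intermediate
3 | 2-(benzyloxy)-3,4-dimethoxyphenyl formate (not isolated) | COc1ccc(OC=O)c(OCc2ccccc2)c1OC | intermediate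
4 | 2-(benzyloxy)-3,4-dimethoxyphenol | COc1ccc(O)c(OCc2ccccc2)c1OC | intermediate
5 | 2-(benzyloxy)-3,4,4-trimethoxycyclohexa-2,5-dien-1-one | O=C1C=CC(OC)(OC)C(OC)=C1OCc1ccccc1 | intermediate
6 | 2-(benzyloxy)-3,4,4-trimethoxycyclohex-2-en-1-one (not isolated) | O=C1CCC(OC)(OC)C(OC)=C1OCc1ccccc1 | intermediate
7 | 2-hydroxy-3,4,4-trimethoxycyclohex-2-en-1-one | O=C1CCC(OC)(OC)C(OC)=C1O | intermediate
8 | allyl(chloro)dimethylsilane | C=CC[Si](C)(C)Cl | starting material
9 | 2-{[allyl(dimethyl)silyl]oxy}-3,4,4-trimethoxycyclohex-2-en-1-one | O=C1CCC(OC)(OC)C(OC)=C1O[Si](C)(C)CC=C | intermediate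
10 | 3-(benzyloxy)-4-methoxybenzaldehyde | COc1ccc(C=O)cc1OCc1ccccc1 | starting material
11 | 2-(benzyloxy)-1-methoxy-4-vinylbenzene | C=Cc1ccc(OC)c(OCc2ccccc2)c1 | intermediate
12 | 2-({[(E)-3-(3-benzyloxy-4-methoxyphenyl)prop-2-en-1-yl]dimethylsilyl}oxy)-3,4,4-trimethoxycyclohex-2-en-1-one | O=C1CCC(OC)(OC)C(OC)=C1O[Si](C)(C)C/C=C/c1ccc(OC)c(OCc2ccccc2)c1 | intermediate
13 | racemic photoadduct (cis-fused 6–4 ketone with O8–SiMe2–C9 bridge, aryl on the concave face) | O=C1CCC(OC)(OC)[C@]2(OC)[C@H](c4ccc(OC)c(OCc5ccccc5)c4)[C@H]3C[Si](C)(C)O[C@@]123 | intermediate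
14 | allylmagnesium bromide | C=CC[Mg]Br | starting material
15 | racemic C1 allyl carbinol of the photoadduct (C1 epimers) | C=CCC1(O)CCC(OC)(OC)[C@]2(OC)[C@H](c4ccc(OC)c(OCc5ccccc5)c4)[C@H]3C[Si](C)(C)O[C@@]123 | intermediate
16 | racemic 1-allyl-6-(3-benzyloxy-4-methoxyphenyl)-4,4,5-trimethoxy-7-methyl-cis-bicyclo[4.2.0]octane-1,8-diol (C1 epimers) | C=CCC1(O)CCC(OC)(OC)[C@]2(OC)[C@H](c3ccc(OC)c(OCc4ccccc4)c3)[C@@H](C)[C@]12O | intermediate
17 | 1-allyl-6-endo-(3-benzyloxy-4-methoxyphenyl)-4,4,5-trimethoxy-7-exo-methylbicyclo[3.2.1]octan-8-one | C=CC[C@]12CCC(OC)(OC)[C@](OC)([C@H](c3ccc(OC)c(OCc4ccccc4)c3)[C@H]1C)C2=O | intermediate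
18 | 1-allyl-6-endo-(3-benzyloxy-4-methoxyphenyl)-4,4,5-trimethoxy-7-exo-methylbicyclo[3.2.1]octan-8-ol, hydroxyl syn to C2–C4 (not isolated) | C=CC[C@]12CCC(OC)(OC)[C@](OC)([C@H](c3ccc(OC)c(OCc4ccccc4)c3)[C@H]1C)[C@H]2O | intermediate
19 | 1-allyl-6-endo-(3-benzyloxy-4-methoxyphenyl)-8-hydroxy-5-methoxy-7-exo-methylbicyclo[3.2.1]octan-4-one | C=CC[C@]12CCC(=O)[C@](OC)([C@H](c3ccc(OC)c(OCc4ccccc4)c3)[C@H]1C)[C@H]2O | intermediate
20 | dilithium C3–C4 enolate C8 alkoxide of 19 (not isolated) | C=CC[C@]12CC=C([O-])[C@](OC)([C@H](c3ccc(OC)c(OCc4ccccc4)c3)[C@H]1C)[C@H]2[O-].[Li+].[Li+] | intermediate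
21 | 1-allyl-6-endo-(3-benzyloxy-4-methoxyphenyl)-3,8-dihydroxy-5-methoxy-7-exo-methylbicyclo[3.2.1]octan-4-one | C=CC[C@]12C[C@@H](O)C(=O)[C@](OC)([C@H](c3ccc(OC)c(OCc4ccccc4)c3)[C@H]1C)[C@H]2O | intermediate
22 | 1-allyl-6-endo-(3-benzyloxy-4-methoxyphenyl)-3,8-dihydroxy-5-methoxy-7-exo-methylbicyclo[3.2.1]oct-2-en-4-one | C=CC[C@]12C=C(O)C(=O)[C@](OC)([C@H](c3ccc(OC)c(OCc4ccccc4)c3)[C@H]1C)[C@H]2O | intermediate
23 | 1-allyl-6-endo-(3-benzyloxy-4-methoxyphenyl)-8-hydroxy-3,5-dimethoxy-7-exo-methylbicyclo[3.2.1]oct-2-en-4-one | C=CC[C@]12C=C(OC)C(=O)[C@](OC)([C@H](c3ccc(OC)c(OCc4ccccc4)c3)[C@H]1C)[C@H]2O | intermediate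
24 | 1-allyl-6-endo-(3-benzyloxy-4-methoxyphenyl)-8-hydroxy-3,5-dimethoxy-7-exo-methylbicyclo[3.2.1]octan-4-one | C=CC[C@]12C[C@H](OC)C(=O)[C@](OC)([C@H](c3ccc(OC)c(OCc4ccccc4)c3)[C@H]1C)[C@H]2O | intermediate
25 | (1S,3S,5S,6S,7R,8S)-1-allyl-8-hydroxy-6-(3-hydroxy-4-methoxyphenyl)-3,5-dimethoxy-7-methylbicyclo[3.2.1]octan-4-one | C=CC[C@]12C[C@H](OC)C(=O)[C@](OC)([C@H](c3ccc(OC)c(O)c3)[C@H]1C)[C@H]2O | target

**Step count**

Total steps: 17. Longest linear sequence: 16 (steps 1–5 and 7–17).

**Steps most likely to fail**

Step 8. The styrene triplet may relax by E/Z isomerisation faster than it attacks the fully substituted carbon C8, or the 1,4-diradical may close with the aryl group on the same face as C9. Fallback: from 12 the same two bonds are made by hole catalysis in place of energy transfer. A photoexcited pyrylium salt (2,4,6-tris(4-methoxyphenyl)pyrylium tetrafluoroborate, blue light, CH2Cl2) oxidises the arylalkene to its radical cation, and the nucleophilic α-carbon C8 of the vinylogous ester attacks C7. The benzylic radical at C6 and the methoxy-stabilised cation at C5 then close the four-membered ring, and back electron transfer releases 13. Because arylcyclobutane radical cations can reopen, the isomer with the aryl group trans to C9 should be reached under equilibrating conditions. The fallback returns to the route at 13 and makes no new compound (F0).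

Step 11. The acid needed to ionise C1–OH may also ionise and solvolyse the C4 ketal, so that the ketal is lost before or during the shift. The ring bond C8–C5 may also compete with C8–C7 as the migrating bond. Fallback: from 16 the ketal is given up on purpose. Trifluoroacetic acid–water at 0 °C hydrolyses the ketal (water captures the C4 oxocarbenium ion faster than any skeletal shift) and effects the same pinacol ring expansion in a non-nucleophilic, more ionising medium. This gives 1-allyl-6-endo-(3-benzyloxy-4-methoxyphenyl)-5-methoxy-7-exo-methylbicyclo[3.2.1]octane-4,8-dione F1, which is resolved on the same chiral phase. The C4 carbonyl, which has one quaternary neighbour, is then re-ketalised with HC(OMe)3, MeOH and camphorsulfonic acid, now without any cyclobutane present, while the bridging C8 carbonyl between two quaternary bridgeheads stays free. This returns to the route at 17.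

Step 12. Facial selectivity may be poor: the exo methyl group on C7 hinders the face over the two-carbon bridge, so hydride may enter from the side of the three-carbon bridge and give the C8 epimer. Fallback: from 17 the ketone is reduced by electron transfer (SmI2, H2O, Et3N, THF) in place of nucleophilic hydride. The ketyl and the derived organosamarium species are configurationally labile, so the C8–H bond forms under product-stability control. This should favour the hydroxyl that avoids the C9 methyl group and is hydrogen-bonded to the axial ketal methoxy group. The C5–OMe bond lies in the nodal plane of the ketyl and should not be expelled. This gives 18, which is hydrolysed as in step 12 to 19; no new compound is made (F0).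

Further compounds
F0 | step 8 | none | none
F1 | step 11 | 1-allyl-6-endo-(3-benzyloxy-4-methoxyphenyl)-5-methoxy-7-exo-methylbicyclo[3.2.1]octane-4,8-dione | C=CC[C@]12CCC(=O)[C@](OC)([C@H](c3ccc(OC)c(OCc4ccccc4)c3)[C@H]1C)C2=O
F0 | step 12 | none | none
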